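**Plan**
- Cuts, in retrosynthetic order: all benzyl ethers; then, in one operation, the middle-unit bonds C-4–C-8(bottom unit) and C-2–C-3 (ring C), with C-2 stored as a benzylidene acetal; then the C-3–O ester (alkyne + gallic acid), C-4a–C-4 (formyl → ethynyl) and C-4(top)–C-8(middle) (ketone + aryllithium).
- Enabling feature: in ring C of the middle unit, C-2 is an O-1-bound benzylic carbon (an oxocarbenium once unmasked), C-3 carries the ester oxygen, and C-4 is benzylic to the 5,7,8a-trioxygenated ring A. A (Z)-2-acyloxyvinyl group on C-4a can therefore attack C-2 through C-3 and leave exactly the flavan C-4 cation that a flavan C-8 captures. The cis 3-OH of the top unit lies five atoms from the middle O-1, so these two oxygens can hold C-2 as a seven-membered acetal.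
- Forward order: top unit from (−)-epicatechin (4-ketone) → ring A of the middle unit added at C-4 (3,4-cis) → formyl, acetal (brings C-2 and ring B), alkyne, (Z)-enol gallate → cascade closes middle ring C and joins the bottom unit → debenzylation.
- Stereochemistry: top and bottom units come from (−)-epicatechin; top C-4 is set by β-face hydride delivery to the C-4 cation; middle C-2/C-3 cis comes from the Z alkene in a chair Prins transition state, C-4 trans from anti opening of the acyloxonium ion, and the absolute sense is relayed from the top unit through the acetal.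

Key step: step 15

Remark on the structure: the top unit is read as drawn, 2R,3R with the C-4 aryl bond cis to 3-OH (4α, all-cis); the middle unit is 2,3-cis-3,4-trans (4β) and the bottom unit is (−)-epicatechin 3-O-gallate.

**Step 1**
Reactants: 1 (−)-epicatechin; 2 benzyl bromide
Product: 3 5,7,3',4'-tetra-O-benzyl-(−)-epicatechin
Conditions: BnBr (4.2 equiv), K2CO3, DMF, 0 °C → rt, argon
Reagents that add atoms: benzyl bromide (2), BrCc1ccccc1
Why: Williamson etherification; K2CO3 deprotonates only the four phenols, so the aliphatic 3-OH should stay free, and low temperature without air should avoid C-2 epimerization.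

**Step 2**
Reactants: 3 5,7,3',4'-tetra-O-benzyl-(−)-epicatechin; 4 3,4,5-tris(benzyloxy)benzoic acid
Product: 5 5,7,3',4'-tetra-O-benzyl-(−)-epicatechin 3-O-[3,4,5-tris(benzyloxy)benzoate]
Conditions: DCC, DMAP, CH2Cl2, rt
Reagents that add atoms: 3,4,5-tris(benzyloxy)benzoic acid (4), OC(=O)c1cc(OCc5ccccc5)c(OCc5ccccc5)c(OCc5ccccc5)c1
Why: Steglich esterification of the axial 3-OH gives the bottom-unit nucleophile with C-8 free; no stereocentre is touched.

**Step 3**
Reactants: 3 5,7,3',4'-tetra-O-benzyl-(−)-epicatechin; 6 tert-butyldimethylsilyl chloride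
Product: 7 3-O-(tert-butyldimethylsilyl)-5,7,3',4'-tetra-O-benzyl-(−)-epicatechin
Conditions: TBSCl, imidazole, DMF, rt
Reagents that add atoms: tert-butyldimethylsilyl chloride (6), CC(C)(C)[Si](C)(C)Cl
Why: Silylation of the secondary alcohol masks 3-OH with a group that survives the oxidations, the aryllithium and brief acid, and can later be removed without touching benzyl ethers.

**Step 4**
Reactants: 7 3-O-(tert-butyldimethylsilyl)-5,7,3',4'-tetra-O-benzyl-(−)-epicatechin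
Product: 8 4β-hydroxy-3-O-(tert-butyldimethylsilyl)-5,7,3',4'-tetra-O-benzyl-(−)-epicatechin
Conditions: DDQ (2 equiv), CH2Cl2/H2O (18:1), rt
Reagents that add atoms: water, O
Why: DDQ benzylic oxidation removes hydride from C-4 (activated by ring A) and water traps the cation anti to the 3-silyloxy group; the C-4 configuration is erased in step 5.

**Step 5**
Reactants: 8 4β-hydroxy-3-O-(tert-butyldimethylsilyl)-5,7,3',4'-tetra-O-benzyl-(−)-epicatechin
Product: 9 (2R,3S)-5,7-bis(benzyloxy)-2-[3,4-bis(benzyloxy)phenyl]-3-(tert-butyldimethylsilyloxy)chroman-4-one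
Conditions: nPr4N[RuO4] (5 mol%), N-methylmorpholine N-oxide, 4 Å MS, CH2Cl2, rt
Reagents that add atoms: none
Why: Ley–Griffith oxidation of the benzylic alcohol under neutral conditions should give the ketone without enolization at C-3 or β-elimination of the ring oxygen.

**Step 6**
Reactants: 10 3,5-bis(benzyloxy)phenol; 11 N-bromosuccinimide
Product: 12 2-bromo-3,5-bis(benzyloxy)phenol
Conditions: NBS (1.0 equiv), iPr2NH (10 mol%), CH2Cl2, −78 → 0 °C
Reagents that add atoms: N-bromosuccinimide (11), O=C1CCC(=O)N1Br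
Why: Amine-mediated electrophilic bromination of a phenol is delivered ortho to the hydroxyl, and the ortho position is also less hindered than the position between the two benzyloxy groups.

**Step 7**
Reactants: 12 2-bromo-3,5-bis(benzyloxy)phenol; 13 chloromethyl methyl ether
Product: 14 1-bromo-2,4-bis(benzyloxy)-6-(methoxymethoxy)benzene
Conditions: MOMCl, iPr2NEt, CH2Cl2, 0 °C → rt
Reagents that add atoms: chloromethyl methyl ether (13), COCCl
Why: O-Alkylation removes the acidic proton before halogen–lithium exchange and marks the one oxygen of ring A that will become O-1 of the middle unit.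

**Step 8**
Reactants: 14 1-bromo-2,4-bis(benzyloxy)-6-(methoxymethoxy)benzene; 9 (2R,3S)-5,7-bis(benzyloxy)-2-[3,4-bis(benzyloxy)phenyl]-3-(tert-butyldimethylsilyloxy)chroman-4-one
Product: 16 4β-[2,4-bis(benzyloxy)-6-(methoxymethoxy)phenyl]-4α-hydroxy-3-O-(tert-butyldimethylsilyl)-5,7,3',4'-tetra-O-benzyl-(−)-epicatechin, via aryllithium 15 (not isolated)
Conditions: 14 (1.5 equiv), nBuLi, THF, −78 °C; then 9, −78 → −40 °C; aq. NH4Cl
Reagents that add atoms: none
Why: Bromine–lithium exchange followed by 1,2-addition of the aryllithium to the ketone, expected anti to the 2-aryl and 3-silyloxy groups; the carbinol configuration is removed in step 9.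

**Step 9**
Reactants: 16 4β-[2,4-bis(benzyloxy)-6-(methoxymethoxy)phenyl]-4α-hydroxy-3-O-(tert-butyldimethylsilyl)-5,7,3',4'-tetra-O-benzyl-(−)-epicatechin
Product: 18 3-O-(tert-butyldimethylsilyl)-5,7,3',4'-tetra-O-benzyl-epicatechin-(4α→2)-[3,5-bis(benzyloxy)phenol], via methoxymethyl ether 17 (not isolated)
Conditions: nBu3SnH (3 equiv), CF3CO2H (10 equiv), CH2Cl2, 0 °C → rt
Reagents that add atoms: none
Why: Ionic hydrogenation; the acid ionizes the doubly benzylic tertiary alcohol and the bulky stannane should deliver hydride to the β face, anti to the 2-aryl and 3-silyloxy groups, placing the new aryl group cis to O-3 (all-cis top unit), while the same acid cleaves the aryl methoxymethyl ether and the stannane reduces the methoxymethyl cation.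

**Step 10**
Reactants: 18 3-O-(tert-butyldimethylsilyl)-5,7,3',4'-tetra-O-benzyl-epicatechin-(4α→2)-[3,5-bis(benzyloxy)phenol]; 19 formaldehyde (as paraformaldehyde)
Product: 20 3-O-(tert-butyldimethylsilyl)-5,7,3',4'-tetra-O-benzyl-epicatechin-(4α→3)-[4,6-bis(benzyloxy)-2-hydroxybenzaldehyde]
Conditions: MgCl2 (2 equiv), Et3N (4 equiv), (CH2O)n (6 equiv), THF, reflux
Reagents that add atoms: formaldehyde (as paraformaldehyde, 19), C=O
Why: Magnesium phenoxide-directed ortho-formylation (hydroxymethylation, then hydride transfer to a second formaldehyde) can reach only the single free ortho position, the future C-4a; the CH between the two benzyloxy groups is not ortho to the phenol.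

**Step 11**
Reactants: 20 3-O-(tert-butyldimethylsilyl)-5,7,3',4'-tetra-O-benzyl-epicatechin-(4α→3)-[4,6-bis(benzyloxy)-2-hydroxybenzaldehyde]
Product: 21 5,7,3',4'-tetra-O-benzyl-epicatechin-(4α→3)-[4,6-bis(benzyloxy)-2-hydroxybenzaldehyde]
Conditions: HF·pyridine, THF/pyridine, 0 °C → rt
Reagents that add atoms: none
Why: Fluoride-driven desilylation frees the top 3-OH; benzyl ethers, the aldehyde and the C-4 aryl bond should be inert.

**Step 12**
Reactants: 21 5,7,3',4'-tetra-O-benzyl-epicatechin-(4α→3)-[4,6-bis(benzyloxy)-2-hydroxybenzaldehyde]; 22 3,4-bis(benzyloxy)benzaldehyde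
Product: 23 cyclic 3,4-bis(benzyloxy)benzylidene acetal of 21 bridging the top 3-O and the phenol oxygen (seven-membered 1,3-dioxepine; acetal carbon R; formyl group retained)
Conditions: 22 (1.5 equiv), PPTS (10 mol%), benzene, reflux, Dean–Stark trap over 4 Å MS
Reagents that add atoms: 3,4-bis(benzyloxy)benzaldehyde (22), O=Cc1ccc(OCc5ccccc5)c(OCc5ccccc5)c1
Why: Acid-catalysed acetalization of a 2-(2-hydroxyaryl)ethanol-type diol, possible because O-3 and the C-4 aryl bond of the top unit are cis (gauche); thermodynamic control should place the aryl group exo, and this acetal carbon loses its configuration in step 15.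

**Step 13**
Reactants: 23 cyclic benzylidene acetal aldehyde; 24 dimethyl (1-diazo-2-oxopropyl)phosphonate
Product: 25 cyclic benzylidene acetal bearing an ethynyl group in place of the formyl group
Conditions: 24 (2 equiv), K2CO3, MeOH/THF, rt
Reagents that add atoms: dimethyl (1-diazo-2-oxopropyl)phosphonate (24), COP(=O)(OC)C(=[N+]=[N-])C(C)=O
Why: Seyferth–Gilbert homologation with the Ohira–Bestmann reagent turns the aldehyde into the terminal alkyne (future C-4 and C-3) under mild base that the acetal tolerates.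

**Step 14**
Reactants: 25 ethynyl acetal; 4 3,4,5-tris(benzyloxy)benzoic acid
Product: 26 (Z)-2-aryl-vinyl 3,4,5-tris(benzyloxy)benzoate of the ethynyl acetal [(Z)-enol gallate]
Conditions: 4 (1.3 equiv), [RuCl2(p-cymene)]2 (2 mol%), P(4-ClC6H4)3 (6 mol%), DMAP (8 mol%), toluene, 60 °C
Reagents that add atoms: 3,4,5-tris(benzyloxy)benzoic acid (4), OC(=O)c1cc(OCc5ccccc5)c(OCc5ccccc5)c(OCc5ccccc5)c1
Why: Ruthenium-catalysed anti-Markovnikov hydro-oxycarbonylation of a terminal alkyne; carboxylate adds to the α-carbon of the ruthenium vinylidene and should give the (Z)-enol ester, with the galloyl group already on the future O-3.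

**Step 15**
Reactants: 26 (Z)-enol gallate acetal; 5 5,7,3',4'-tetra-O-benzyl-(−)-epicatechin 3-O-[3,4,5-tris(benzyloxy)benzoate]
Product: 30 octadeca-O-benzyl derivative of the target (top 3-OH free), via aryl oxocarbenium triflate 27 (not isolated), via cis-fused dioxolanylium triflate 28 (not isolated), via top 3-O-trimethylsilyl ether 29 (not isolated)
Conditions: 5 (4 equiv), Me3SiOTf (0.2 equiv), 4 Å MS, CH2Cl2, −78 → −40 °C; Et3N; then citric acid, MeOH/CH2Cl2
Reagents that add atoms: none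
Why: Proposed new method: Me3SiOTf silylates the more basic alkyl oxygen (O-3 of the top unit) of the seven-membered acetal and opens it to the E aryl oxocarbenium 27, whose C-2 is attacked by C-3 of the (Z)-2-acyloxystyrene in a Prins cyclization that closes ring C through the C-2–C-3 bond and leaves the ring A-stabilized C-4 cation, held by the galloyl carbonyl as the cis-fused 2-aryl-1,3-dioxolan-2-ylium 28; C-8 of 5 then opens 28 at C-4 in a Friedel–Crafts alkylation and proton/silyl exchange releases the top 3-OH and the catalyst. The closest known reaction types are Prins cyclizations terminated by Friedel–Crafts arylation, segment-coupling Prins reactions started from acetals, and the Lewis acid coupling of flavan C-4 cations bearing a participating 3-O-acyl group with flavan C-8 nucleophiles. Ring C closes in the 6-endo-trig mode (oxocarbenium and alkene both inside the new ring) through a chair-like transition state. C-2 and C-3 should become cis because the aryl group of the E oxocarbenium sits equatorial while the Z geometry forces the acyloxy group axial, and C-4 should become trans to C-3 because the nucleophile must enter anti to the acyloxonium bridge; the absolute sense (2R,3R) is relayed from the top unit, whose 4α configuration places its C-3–O-3 bond, and hence the acetal carbon, on one face of ring A, so that the oxocarbenium is born on that face and should close onto C-3 there before the doubly ortho-flanked aryl–O bond can rotate through the ring plane. The step needs attack through C-3 and not C-4 of the alkene (secured by the weak donor ester oxygen against the trioxygenated aryl group and by 6-endo over 5-exo geometry), C-8 over C-6 attack of 5 (the usual preference of tetra-O-benzyl flavans) and suppression of self-condensation (excess 5, low temperature).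

**Step 16**
Reactants: 30 octadeca-O-benzyl derivative of the target
Product: 31 CNP0279403.2 (target)
Conditions: H2 (1 atm), Pd(OH)2/C, THF/MeOH/H2O (20:1:1), rt
Reagents that add atoms: none
Why: Global hydrogenolysis of the eighteen benzyl ethers; the gallate esters, the benzylic C-2–O-1 ring bonds and all stereocentres should survive these mild neutral conditions.

**Compound list**
1 | (−)-epicatechin | O[C@@H]1Cc2c(O)cc(O)cc2O[C@@H]1c1ccc(O)c(O)c1 | starting material
2 | benzyl bromide | BrCc1ccccc1 | starting material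
3 | 5,7,3',4'-tetra-O-benzyl-(−)-epicatechin | O[C@@H]1Cc2c(OCc5ccccc5)cc(OCc5ccccc5)cc2O[C@@H]1c1ccc(OCc5ccccc5)c(OCc5ccccc5)c1 | intermediate
4 | 3,4,5-tris(benzyloxy)benzoic acid | OC(=O)c1cc(OCc5ccccc5)c(OCc5ccccc5)c(OCc5ccccc5)c1 | starting material
5 | 5,7,3',4'-tetra-O-benzyl-(−)-epicatechin 3-O-[3,4,5-tris(benzyloxy)benzoate] (bottom unit) | O=C(O[C@@H]1Cc2c(OCc5ccccc5)cc(OCc5ccccc5)cc2O[C@@H]1c1ccc(OCc5ccccc5)c(OCc5ccccc5)c1)c1cc(OCc5ccccc5)c(OCc5ccccc5)c(OCc5ccccc5)c1 | intermediate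
6 | tert-butyldimethylsilyl chloride | CC(C)(C)[Si](C)(C)Cl | starting material
7 | 3-O-TBS-5,7,3',4'-tetra-O-benzyl-(−)-epicatechin | CC(C)(C)[Si](C)(C)O[C@@H]1Cc2c(OCc5ccccc5)cc(OCc5ccccc5)cc2O[C@@H]1c1ccc(OCc5ccccc5)c(OCc5ccccc5)c1 | intermediate
8 | 4β-hydroxy-3-O-TBS-5,7,3',4'-tetra-O-benzyl-(−)-epicatechin | CC(C)(C)[Si](C)(C)O[C@@H]1[C@@H](O)c2c(OCc5ccccc5)cc(OCc5ccccc5)cc2O[C@@H]1c1ccc(OCc5ccccc5)c(OCc5ccccc5)c1 | intermediate
9 | (2R,3S)-5,7-bis(benzyloxy)-2-[3,4-bis(benzyloxy)phenyl]-3-(TBS-oxy)chroman-4-one | CC(C)(C)[Si](C)(C)O[C@@H]1C(=O)c2c(OCc5ccccc5)cc(OCc5ccccc5)cc2O[C@@H]1c1ccc(OCc5ccccc5)c(OCc5ccccc5)c1 | intermediate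
10 | 3,5-bis(benzyloxy)phenol | Oc1cc(OCc5ccccc5)cc(OCc5ccccc5)c1 | starting material
11 | N-bromosuccinimide | O=C1CCC(=O)N1Br | starting material
12 | 2-bromo-3,5-bis(benzyloxy)phenol | Oc1cc(OCc5ccccc5)cc(OCc5ccccc5)c1Br | intermediate
13 | chloromethyl methyl ether | COCCl | starting material
14 | 1-bromo-2,4-bis(benzyloxy)-6-(methoxymethoxy)benzene | COCOc1cc(OCc5ccccc5)cc(OCc5ccccc5)c1Br | intermediate
15 | [2,4-bis(benzyloxy)-6-(methoxymethoxy)phenyl]lithium | COCOc1cc(OCc5ccccc5)cc(OCc5ccccc5)c1[Li] | intermediate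
16 | 4β-aryl-4α-hydroxy carbinol of the top unit (aryl = 2,4-bis(benzyloxy)-6-(methoxymethoxy)phenyl; 3-O-TBS) | CC(C)(C)[Si](C)(C)O[C@@H]1[C@@](O)(c3c(OCOC)cc(OCc5ccccc5)cc3OCc5ccccc5)c2c(OCc5ccccc5)cc(OCc5ccccc5)cc2O[C@@H]1c1ccc(OCc5ccccc5)c(OCc5ccccc5)c1 | intermediate
17 | 4α-aryl top unit, methoxymethyl ether (3-O-TBS; all-cis) | CC(C)(C)[Si](C)(C)O[C@@H]1[C@H](c3c(OCOC)cc(OCc5ccccc5)cc3OCc5ccccc5)c2c(OCc5ccccc5)cc(OCc5ccccc5)cc2O[C@@H]1c1ccc(OCc5ccccc5)c(OCc5ccccc5)c1 | intermediate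
18 | 3-O-TBS-5,7,3',4'-tetra-O-benzyl-epicatechin-(4α→2)-[3,5-bis(benzyloxy)phenol] | CC(C)(C)[Si](C)(C)O[C@@H]1[C@H](c3c(O)cc(OCc5ccccc5)cc3OCc5ccccc5)c2c(OCc5ccccc5)cc(OCc5ccccc5)cc2O[C@@H]1c1ccc(OCc5ccccc5)c(OCc5ccccc5)c1 | intermediate
19 | formaldehyde (used as paraformaldehyde) | C=O | starting material
20 | 3-O-TBS-5,7,3',4'-tetra-O-benzyl-epicatechin-(4α→3)-[4,6-bis(benzyloxy)-2-hydroxybenzaldehyde] | CC(C)(C)[Si](C)(C)O[C@@H]1[C@H](c3c(O)c(C=O)c(OCc5ccccc5)cc3OCc5ccccc5)c2c(OCc5ccccc5)cc(OCc5ccccc5)cc2O[C@@H]1c1ccc(OCc5ccccc5)c(OCc5ccccc5)c1 | intermediate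
21 | 5,7,3',4'-tetra-O-benzyl-epicatechin-(4α→3)-[4,6-bis(benzyloxy)-2-hydroxybenzaldehyde] | O[C@@H]1[C@H](c3c(O)c(C=O)c(OCc5ccccc5)cc3OCc5ccccc5)c2c(OCc5ccccc5)cc(OCc5ccccc5)cc2O[C@@H]1c1ccc(OCc5ccccc5)c(OCc5ccccc5)c1 | intermediate
22 | 3,4-bis(benzyloxy)benzaldehyde | O=Cc1ccc(OCc5ccccc5)c(OCc5ccccc5)c1 | starting material
23 | seven-membered 3,4-bis(benzyloxy)benzylidene acetal of 21 (top O-3 and middle O-1 on the acetal carbon; formyl on the future C-4a) | O=Cc1c(OCc5ccccc5)cc(OCc5ccccc5)c2c1O[C@H](c1ccc(OCc5ccccc5)c(OCc5ccccc5)c1)O[C@@H]1[C@H]2c2c(OCc5ccccc5)cc(OCc5ccccc5)cc2O[C@@H]1c1ccc(OCc5ccccc5)c(OCc5ccccc5)c1 | intermediate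
24 | dimethyl (1-diazo-2-oxopropyl)phosphonate | COP(=O)(OC)C(=[N+]=[N-])C(C)=O | starting material
25 | ethynyl analogue of acetal 23 | C#Cc1c(OCc5ccccc5)cc(OCc5ccccc5)c2c1O[C@H](c1ccc(OCc5ccccc5)c(OCc5ccccc5)c1)O[C@@H]1[C@H]2c2c(OCc5ccccc5)cc(OCc5ccccc5)cc2O[C@@H]1c1ccc(OCc5ccccc5)c(OCc5ccccc5)c1 | intermediate
26 | (Z)-enol 3,4,5-tris(benzyloxy)benzoate of the acetal (key-step substrate) | O=C(O/C=C\c1c(OCc5ccccc5)cc(OCc5ccccc5)c2c1O[C@H](c1ccc(OCc5ccccc5)c(OCc5ccccc5)c1)O[C@@H]1[C@H]2c2c(OCc5ccccc5)cc(OCc5ccccc5)cc2O[C@@H]1c1ccc(OCc5ccccc5)c(OCc5ccccc5)c1)c1cc(OCc5ccccc5)c(OCc5ccccc5)c(OCc5ccccc5)c1 | intermediate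
27 | aryl oxocarbenium triflate (C-2 cation on O-1; top 3-O-SiMe3) | O=C(O/C=C\c1c(OCc5ccccc5)cc(OCc5ccccc5)c([C@@H]2c3c(OCc5ccccc5)cc(OCc5ccccc5)cc3O[C@H](c3ccc(OCc5ccccc5)c(OCc5ccccc5)c3)[C@@H]2O[Si](C)(C)C)c1[O+]=Cc1ccc(OCc5ccccc5)c(OCc5ccccc5)c1)c1cc(OCc5ccccc5)c(OCc5ccccc5)c(OCc5ccccc5)c1.[O-]S(=O)(=O)C(F)(F)F | intermediate
28 | 3,4-cis-fused 2-aryl-1,3-dioxolan-2-ylium triflate of the new flavan (ring C closed; top 3-O-SiMe3) | C6(=[O+][C@@H]7c2c(OCc5ccccc5)cc(OCc5ccccc5)c([C@@H]8c3c(OCc5ccccc5)cc(OCc5ccccc5)cc3O[C@H](c3ccc(OCc5ccccc5)c(OCc5ccccc5)c3)[C@@H]8O[Si](C)(C)C)c2O[C@H](c2ccc(OCc5ccccc5)c(OCc5ccccc5)c2)[C@@H]7O6)c1cc(OCc5ccccc5)c(OCc5ccccc5)c(OCc5ccccc5)c1.[O-]S(=O)(=O)C(F)(F)F | intermediate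
29 | top 3-O-trimethylsilyl ether of 30 | O=C(O[C@@H]1[C@@H](c2c(OCc5ccccc5)cc(OCc5ccccc5)c3c2O[C@H](c2ccc(OCc5ccccc5)c(OCc5ccccc5)c2)[C@H](OC(=O)c2cc(OCc5ccccc5)c(OCc5ccccc5)c(OCc5ccccc5)c2)C3)c2c(OCc5ccccc5)cc(OCc5ccccc5)c([C@@H]3c4c(OCc5ccccc5)cc(OCc5ccccc5)cc4O[C@H](c4ccc(OCc5ccccc5)c(OCc5ccccc5)c4)[C@@H]3O[Si](C)(C)C)c2O[C@@H]1c1ccc(OCc5ccccc5)c(OCc5ccccc5)c1)c1cc(OCc5ccccc5)c(OCc5ccccc5)c(OCc5ccccc5)c1 | intermediate
30 | octadeca-O-benzyl derivative of the target (top 3-OH free) | O=C(O[C@@H]1[C@@H](c2c(OCc5ccccc5)cc(OCc5ccccc5)c3c2O[C@H](c2ccc(OCc5ccccc5)c(OCc5ccccc5)c2)[C@H](OC(=O)c2cc(OCc5ccccc5)c(OCc5ccccc5)c(OCc5ccccc5)c2)C3)c2c(OCc5ccccc5)cc(OCc5ccccc5)c([C@@H]3c4c(OCc5ccccc5)cc(OCc5ccccc5)cc4O[C@H](c4ccc(OCc5ccccc5)c(OCc5ccccc5)c4)[C@@H]3O)c2O[C@@H]1c1ccc(OCc5ccccc5)c(OCc5ccccc5)c1)c1cc(OCc5ccccc5)c(OCc5ccccc5)c(OCc5ccccc5)c1 | intermediate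
31 | CNP0279403.2 | O=C(O[C@@H]1[C@@H](c2c(O)cc(O)c3c2O[C@H](c2ccc(O)c(O)c2)[C@H](OC(=O)c2cc(O)c(O)c(O)c2)C3)c2c(O)cc(O)c([C@@H]3c4c(O)cc(O)cc4O[C@H](c4ccc(O)c(O)c4)[C@@H]3O)c2O[C@@H]1c1ccc(O)c(O)c1)c1cc(O)c(O)c(O)c1 | target

**Count and risks**
Total step count: 16. Longest linear sequence: 13 steps (1 → 3 → 7 → 8 → 9 → 16 → 18 → 20 → 21 → 23 → 25 → 26 → 30 → 31).

Step 15 (most likely to fail). What may go wrong: the oxocarbenium may rotate about the aryl–O bond before ring closure, so that facial control is lost and the mirror-configured middle unit forms; the bottom unit may attack C-2 directly; the enol ester may be protonated by triflic acid. Fallback by known chain-extension chemistry, starting from 3 and returning to the route at 30: bromination of 3 with NBS should give 8-bromo-5,7,3',4'-tetra-O-benzyl-(−)-epicatechin F1. DDQ with 2-ethoxyethanol should give its 4β-(2-ethoxyethoxy) ether F2. Me3SiOTf-mediated condensation of F2 with excess 3 should give the 8-bromo 4β→8 dimer diol F3, the bromine blocking self-condensation. Deprotonation of both hydroxyls (MeLi), bromine–lithium exchange (tBuLi) and addition to ketone 9 should give the trimeric carbinol F4. Reduction with nBu3SnH/CF3CO2H should give the 4α-linked trimer diol F5. Double esterification with 4 (DCC, DMAP) should give the top 3-O-TBS digallate F6, and HF·pyridine then gives 30. Here the middle unit comes from the chiral pool, so no new ring C bond has to be made selectively.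

Step 14. What may go wrong: the carboxylic acid may open the acid-labile acetal at 60 °C, the hindered alkyne may react slowly, or Z selectivity may erode. Fallback from 25 back to 26 without acid or heat: rhodium-catalysed trans-hydroboration ([RhCl(cod)]2, P(iPr)3, Et3N, pinacolborane) should give the (Z)-alkenyl pinacolboronate F7. Brief treatment with KHF2 should give the potassium (Z)-alkenyltrifluoroborate F8. Chan–Lam-type oxidative coupling with acid 4 (Cu(OAc)2, DMAP, O2, 4 Å MS, CH2Cl2) should then form the enol C–O bond with retention of alkene geometry to give 26.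

Step 12. What may go wrong: the equilibrium for a seven-membered mixed phenol/alcohol acetal may be unfavourable, and the hydrogen-bonded phenol may react sluggishly or form intermolecular acetals. Fallback from 21 back to 23 by an oxidative, irreversible ring closure: selective O-alkylation of the phenol with 3,4-bis(benzyloxy)benzyl bromide (K2CO3, DMF) should give the 3,4-bis(benzyloxy)benzyl aryl ether F9. DDQ in anhydrous CH2Cl2 over 4 Å MS should then oxidize the electron-rich benzylic ether to its cation, which the neighbouring top 3-OH traps to give acetal 23.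

**Further compounds**
F1 | step 15 | 8-bromo-5,7,3',4'-tetra-O-benzyl-(−)-epicatechin | O[C@@H]1Cc2c(OCc5ccccc5)cc(OCc5ccccc5)c(Br)c2O[C@@H]1c1ccc(OCc5ccccc5)c(OCc5ccccc5)c1
F2 | step 15 | 8-bromo-4β-(2-ethoxyethoxy)-5,7,3',4'-tetra-O-benzyl-(−)-epicatechin | O[C@@H]1[C@@H](OCCOCC)c2c(OCc5ccccc5)cc(OCc5ccccc5)c(Br)c2O[C@@H]1c1ccc(OCc5ccccc5)c(OCc5ccccc5)c1
F3 | step 15 | 8-bromo-octa-O-benzyl epicatechin-(4β→8)-epicatechin (both 3-OH free) | O[C@@H]1[C@@H](c2c(OCc5ccccc5)cc(OCc5ccccc5)c3c2O[C@H](c2ccc(OCc5ccccc5)c(OCc5ccccc5)c2)[C@H](O)C3)c2c(OCc5ccccc5)cc(OCc5ccccc5)c(Br)c2O[C@@H]1c1ccc(OCc5ccccc5)c(OCc5ccccc5)c1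
F4 | step 15 | trimeric carbinol (top unit 4-hydroxy, 3-O-TBS; middle and bottom 3-OH free) | O[C@@H]1[C@@H](c2c(OCc5ccccc5)cc(OCc5ccccc5)c3c2O[C@H](c2ccc(OCc5ccccc5)c(OCc5ccccc5)c2)[C@H](O)C3)c2c(OCc5ccccc5)cc(OCc5ccccc5)c([C@@]3(O)c4c(OCc5ccccc5)cc(OCc5ccccc5)cc4O[C@H](c4ccc(OCc5ccccc5)c(OCc5ccccc5)c4)[C@@H]3O[Si](C)(C)C(C)(C)C)c2O[C@@H]1c1ccc(OCc5ccccc5)c(OCc5ccccc5)c1
F5 | step 15 | dodeca-O-benzyl 4α→8, 4β→8 trimer (top 3-O-TBS; middle and bottom 3-OH free) | O[C@@H]1[C@@H](c2c(OCc5ccccc5)cc(OCc5ccccc5)c3c2O[C@H](c2ccc(OCc5ccccc5)c(OCc5ccccc5)c2)[C@H](O)C3)c2c(OCc5ccccc5)cc(OCc5ccccc5)c([C@@H]3c4c(OCc5ccccc5)cc(OCc5ccccc5)cc4O[C@H](c4ccc(OCc5ccccc5)c(OCc5ccccc5)c4)[C@@H]3O[Si](C)(C)C(C)(C)C)c2O[C@@H]1c1ccc(OCc5ccccc5)c(OCc5ccccc5)c1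
F6 | step 15 | top 3-O-TBS ether of 30 | O=C(O[C@@H]1[C@@H](c2c(OCc5ccccc5)cc(OCc5ccccc5)c3c2O[C@H](c2ccc(OCc5ccccc5)c(OCc5ccccc5)c2)[C@H](OC(=O)c2cc(OCc5ccccc5)c(OCc5ccccc5)c(OCc5ccccc5)c2)C3)c2c(OCc5ccccc5)cc(OCc5ccccc5)c([C@@H]3c4c(OCc5ccccc5)cc(OCc5ccccc5)cc4O[C@H](c4ccc(OCc5ccccc5)c(OCc5ccccc5)c4)[C@@H]3O[Si](C)(C)C(C)(C)C)c2O[C@@H]1c1ccc(OCc5ccccc5)c(OCc5ccccc5)c1)c1cc(OCc5ccccc5)c(OCc5ccccc5)c(OCc5ccccc5)c1
F7 | step 14 | (Z)-alkenyl pinacolboronate of acetal 25 | B1(OC(C)(C)C(C)(C)O1)/C=C\c1c(OCc5ccccc5)cc(OCc5ccccc5)c2c1O[C@H](c1ccc(OCc5ccccc5)c(OCc5ccccc5)c1)O[C@@H]1[C@H]2c2c(OCc5ccccc5)cc(OCc5ccccc5)cc2O[C@@H]1c1ccc(OCc5ccccc5)c(OCc5ccccc5)c1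
F8 | step 14 | potassium (Z)-alkenyltrifluoroborate of acetal 25 | [K+].F[B-](F)(F)/C=C\c1c(OCc5ccccc5)cc(OCc5ccccc5)c2c1O[C@H](c1ccc(OCc5ccccc5)c(OCc5ccccc5)c1)O[C@@H]1[C@H]2c2c(OCc5ccccc5)cc(OCc5ccccc5)cc2O[C@@H]1c1ccc(OCc5ccccc5)c(OCc5ccccc5)c1
F9 | step 12 | O-[3,4-bis(benzyloxy)benzyl] ether of the phenol of 21 (top 3-OH free) | O=Cc1c(OCc5ccccc5)cc(OCc5ccccc5)c([C@@H]2c3c(OCc5ccccc5)cc(OCc5ccccc5)cc3O[C@H](c3ccc(OCc5ccccc5)c(OCc5ccccc5)c3)[C@@H]2O)c1OCc1ccc(OCc5ccccc5)c(OCc5ccccc5)c1
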